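The flask is read when 10% of its substrate is converted, and how early that moment comes depends on how fast the catalyst turns, so the time of reading is part of the problem.

substrate 14 mM; reagent 11.2 mM; free catalyst 70 µM

    catalyst intermediate B ⇌ free catalyst + product (K1 = 0.00285 M, k1 = 1.01 s⁻¹)
    substrate + catalyst intermediate A → catalyst intermediate B (k2 = 257 M⁻¹ s⁻¹)
    reagent ⇌ dormant form (K3 = 1.1, k3 = 0.0125 s⁻¹)
    reagent + free catalyst → catalyst intermediate A (k4 = 143 M⁻¹ s⁻¹)

1. the form that holds most of the catalyst when 10% of the substrate are converted (catalyst intermediate A / free catalyst / catalyst intermediate B)
2. its share of the catalyst then
3. factor on the rate of making product when 10% of the substrate are converted if free catalyst is charged twice over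
4. factor on the rate when 10% of the substrate are converted if free catalyst is charged at 400 µM instead

Minutes of the meeting on this flask. I proposed one quantity, the round time T, the sum of the waits of the catalyst in its three forms during one net turn. The rate is then the catalyst charged over T, and the share of a form is its wait over T.

I defined four rates. Capture of free catalyst by reagent, a, is a pseudo-first-order rate: its constant times the reagent present. Capture of intermediate A by substrate, b, is formed likewise. The release constant of intermediate B is c. The return of free catalyst with product is d. Free catalyst waits one over a, and intermediate A one over b. Intermediate B waits one over c, lengthened by the returns, d over a per net turn.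

I first counted reagent as charged less what the conversion used. That gave a = 1.40 s⁻¹, b = 3.24 s⁻¹ and d = 0.496 s⁻¹, so T = 2.36 s, and the reading would come near 47.3 s.

I then put that time back in. Over it, reagent relaxes towards the dormant form and loses about 35.4%, leaving 6.33 mM. The second round gave T = 2.95 s. Intermediate B waits longer than free catalyst or intermediate A, so I named it the resting state, with 52.0% of the round time.

With free catalyst charged twice over, I divided the first-round time by that factor. This left 7.59 mM of reagent and T = 2.67 s, a rate factor of 2.21.

The forecast named catalyst intermediate B at 51%, with factors 2.25 and 7.1, its ground being “leaving less time for reagent to slip into its dormant form”. It differed slightly from my figures.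

The simulation gives catalyst intermediate B at 51.5% in this flask, reached at 0.778 min, with factors 2.25 and 7.04; its rate is 1.41 mM min⁻¹, and the charge over T gives 1.43 mM min⁻¹. The rate rises faster than the charge in part because reagent is lost to dormant form: the apparent order in free catalyst is 1.2, and 1.0 in the run without that loss. The apparent order in reagent is 0.76, against 0.51 in that run, in part because of the same loss. In the flask charged with 400 µM, the first-round time becomes 8.27 s, leaving 8.88 mM of reagent and T = 2.47 s, so the factor is 6.81, and that flask gives 7.04.

The rate constants were chosen freely; no experiment stands behind them.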